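**Retrosynthetic overview**

1. The target is an (S)-β-acetoxy ketone on a C7 chain between two 4-hydroxy-3-methoxyphenyl rings; the last operations are release of the ketone from a 1,3-dithiane and hydrogenolysis of two O-benzyl groups.
2. Key disconnection: the bond between the carbonyl carbon and the CH2 that separates it from the acetoxy-bearing carbon. A 2-lithio-2-(2-arylethyl)-1,3-dithiane (acyl anion equivalent) opens an (S)-2-(2-arylethyl)oxirane, and the alkoxide is acetylated in the same flask.
3. Enabling feature: the 1,3-dioxygenated unit C(=O)–CH2–CH(OAc). The carbonyl carbon and the neighbouring CH2 are both acceptor carbons, so the carbonyl carbon is polarity-inverted inside a temporary six-membered S–C–S ring, and the CH2/CH–O pair is held as a temporary three-membered oxirane whose C–O bond at the stereocentre is never broken.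
4. Both chain ends carry the same 2-arylethyl group, so both partners come from one aldehyde, 3-(4-benzyloxy-3-methoxyphenyl)propanal (from eugenol): thioacetalisation on one side, Corey–Chaykovsky methylenation and hydrolytic kinetic resolution on the other.
5. Rings: both benzene rings are bought and no ring of the target is built; temporary rings in order are the dithiane (step 4) and the oxirane (step 5), the oxirane being opened in step 7 and the dithiane removed in step 8.

Key step: step 7

Remark: the acetoxy-bearing carbon is (S) as read from the SMILES; no bond to it is made or broken after step 6, and the oxirane CH2 holds the same CIP rank as the later CH2–C(=O) branch, so the (S)-epoxide maps onto the (S)-target.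

**Route**

Step 1
Reactants: 1 eugenol (4-allyl-2-methoxyphenol)
Product: 2 4-allyl-1-(benzyloxy)-2-methoxybenzene (O-benzyleugenol)
Conditions: BnBr (1.1 equiv), K2CO3 (1.5 equiv), acetone, reflux
Reagents that add atoms: benzyl bromide BrCc1ccccc1
Why: Williamson ether synthesis: the phenoxide formed with K2CO3 is benzylated by SN2, the allyl group is inert, and the benzyl ether should survive all later steps until hydrogenolysis.

Step 2
Reactants: 2 4-allyl-1-(benzyloxy)-2-methoxybenzene
Product: 4 3-[4-(benzyloxy)-3-methoxyphenyl]propan-1-ol, via B-alkyl-9-BBN adduct 3 (not isolated)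
Conditions: 9-BBN (1.2 equiv), THF, 0 °C → rt; then 3 M NaOH, 30% H2O2, 0 °C → rt
Reagents that add atoms: hydrogen peroxide OO (hydroxyl oxygen); 9-BBN [H]B1C2CCCC1CCC2 (boron only in 3)
Why: Anti-Markovnikov hydroboration–oxidation: the bulky borane places boron on the terminal carbon of the monosubstituted alkene and alkaline peroxide replaces boron by OH.

Step 3
Reactants: 4 3-[4-(benzyloxy)-3-methoxyphenyl]propan-1-ol
Product: 5 3-[4-(benzyloxy)-3-methoxyphenyl]propanal
Conditions: TEMPO (10 mol%), PhI(OAc)2 (1.1 equiv), CH2Cl2, rt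
Reagents that add atoms: none
Why: Oxoammonium-mediated (TEMPO) oxidation of a primary alcohol should stop at the aldehyde in CH2Cl2 and leave the electron-rich arene and the benzyl ether untouched.

Step 4
Reactants: 5 3-[4-(benzyloxy)-3-methoxyphenyl]propanal
Product: 6 2-{2-[4-(benzyloxy)-3-methoxyphenyl]ethyl}-1,3-dithiane
Conditions: HS(CH2)3SH (1.1 equiv), BF3·OEt2 (0.2 equiv), CH2Cl2, 0 °C
Reagents that add atoms: propane-1,3-dithiol SCCCS
Why: Lewis-acid-catalysed dithioacetalisation of an unhindered aldehyde installs the temporary 1,3-dithiane ring that later reverses the polarity of the carbonyl carbon.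

Step 5
Reactants: 5 3-[4-(benzyloxy)-3-methoxyphenyl]propanal
Product: 7 rac-2-{2-[4-(benzyloxy)-3-methoxyphenyl]ethyl}oxirane
Conditions: Me3S+ I− (1.3 equiv), n-BuLi (1.25 equiv), THF, −10 → 0 °C; then 5, 0 °C → rt
Reagents that add atoms: trimethylsulfonium iodide C[S+](C)C.[I-] (delivers CH2 through its ylide)
Why: Corey–Chaykovsky epoxidation: the unstabilised sulfonium ylide adds to the aldehyde carbonyl and the betaine closes by displacement of Me2S, adding the future chain CH2 and forming the oxirane, with the stereocentre racemic at this stage.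

Step 6
Reactants: 7 rac-2-{2-[4-(benzyloxy)-3-methoxyphenyl]ethyl}oxirane
Product: 8 (S)-2-{2-[4-(benzyloxy)-3-methoxyphenyl]ethyl}oxirane
Conditions: (S,S)-(salen)Co(III)OAc (0.5 mol%), H2O (0.55 equiv), THF (minimal), 0 °C → rt
Reagents that add atoms: none
Why: Jacobsen hydrolytic kinetic resolution: the (S,S)-catalyst is expected to hydrolyse the (R)-epoxide much faster, so the unreacted (S)-epoxide should remain in high enantiomeric purity, which fixes the only stereocentre of the target (configuration and ee to be checked by chiral HPLC before use).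

Step 7
Reactants: 6 2-{2-[4-(benzyloxy)-3-methoxyphenyl]ethyl}-1,3-dithiane; 8 (S)-2-{2-[4-(benzyloxy)-3-methoxyphenyl]ethyl}oxirane
Product: 11 (S)-4-[4-(benzyloxy)-3-methoxyphenyl]-1-(2-{2-[4-(benzyloxy)-3-methoxyphenyl]ethyl}-1,3-dithian-2-yl)butan-2-yl acetate, via 2-lithio-1,3-dithiane 9 (not isolated), via lithium alkoxide 10 (not isolated)
Conditions: 6 (1.2 equiv), t-BuLi (1.15 equiv), THF/HMPA 10:1, −78 °C, 10 min; 8 (1.0 equiv), −78 → −30 °C; then Ac2O (3 equiv), −30 → 0 °C
Reagents that add atoms: acetic anhydride CC(=O)OC(C)=O; tert-butyllithium [Li]C(C)(C)C (lithium only in 9 and 10)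
Why: Corey–Seebach umpolung: t-BuLi removes the C2–H of dithiane 6 to give the sulfur-stabilised carbanion 9, which opens oxirane 8 by SN2 attack at its unsubstituted CH2 carbon and so joins the masked carbonyl carbon to the methylene carbon; the lithium alkoxide 10 is then O-acetylated in the same flask. The closest known reaction type is the opening of terminal epoxides by 2-lithio-2-alkyl-1,3-dithianes with in situ acylation of the resulting alkoxide. No ring is closed: the oxirane is opened and the dithiane ring is only carried along. No new stereocentre is created, because the C–O bond at the carbinol carbon of 8 is never broken and its (S) configuration passes unchanged into 11. The step needs regioselectivity (CH2 over CH of the oxirane, secured by the steric demand of the tertiary dithianyl anion) and chemoselective metalation (dithiane C2–H over the ArO–CH2Ph and ArCH2 hydrogens, secured by double sulfur stabilisation, −78 °C and a slight deficit of base). In one operation it should deliver the whole C7 chain with both arenes, the masked carbonyl, the stereocentre and the acetate, with acetylation done while no ketone is present that could trigger β-elimination.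

Step 8
Reactants: 11 (S)-4-[4-(benzyloxy)-3-methoxyphenyl]-1-(2-{2-[4-(benzyloxy)-3-methoxyphenyl]ethyl}-1,3-dithian-2-yl)butan-2-yl acetate
Product: 12 (S)-1,7-bis[4-(benzyloxy)-3-methoxyphenyl]-5-oxoheptan-3-yl acetate
Conditions: MeI (10 equiv), CaCO3 (5 equiv), MeCN/H2O 9:1, 45 °C
Reagents that add atoms: water O
Why: Alkylative hydrolysis of the S,S-acetal: S-methylation makes sulfur a leaving group and water captures the thionium ion, releasing the ketone under buffered, nearly neutral conditions that should spare the β-acetoxy group, the non-enolisable stereocentre and the electron-rich arenes.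

Step 9
Reactants: 12 (S)-1,7-bis[4-(benzyloxy)-3-methoxyphenyl]-5-oxoheptan-3-yl acetate
Product: 13 (S)-1,7-bis(4-hydroxy-3-methoxyphenyl)-5-oxoheptan-3-yl acetate
Conditions: H2 (1 atm), 10% Pd/C, EtOAc, rt (12 first passed through silica to remove sulfur residues)
Reagents that add atoms: none
Why: Catalytic hydrogenolysis of the two aryl benzyl ethers under neutral conditions; the dialkyl ketone, the non-benzylic secondary acetate and the stereocentre are inert, so the bis-phenol target should result without exposure to base.

**Compound list**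

1 | eugenol (4-allyl-2-methoxyphenol) | C=CCc1ccc(O)c(OC)c1 | starting material
2 | 4-allyl-1-(benzyloxy)-2-methoxybenzene | C=CCc1ccc(OCc2ccccc2)c(OC)c1 | intermediate
3 | B-{3-[4-(benzyloxy)-3-methoxyphenyl]propyl}-9-borabicyclo[3.3.1]nonane | C(CCc1ccc(OCc2ccccc2)c(OC)c1)B1C2CCCC1CCC2 | intermediate (not isolated)
4 | 3-[4-(benzyloxy)-3-methoxyphenyl]propan-1-ol | OCCCc1ccc(OCc2ccccc2)c(OC)c1 | intermediate
5 | 3-[4-(benzyloxy)-3-methoxyphenyl]propanal | O=CCCc1ccc(OCc2ccccc2)c(OC)c1 | intermediate
6 | 2-{2-[4-(benzyloxy)-3-methoxyphenyl]ethyl}-1,3-dithiane | C1CSC(CCc2ccc(OCc3ccccc3)c(OC)c2)SC1 | intermediate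
7 | rac-2-{2-[4-(benzyloxy)-3-methoxyphenyl]ethyl}oxirane | COc1cc(CCC2CO2)ccc1OCc1ccccc1 | intermediate
8 | (S)-2-{2-[4-(benzyloxy)-3-methoxyphenyl]ethyl}oxirane | C1[C@H](CCc2ccc(OCc3ccccc3)c(OC)c2)O1 | intermediate
9 | 2-lithio-2-{2-[4-(benzyloxy)-3-methoxyphenyl]ethyl}-1,3-dithiane | [Li]C1(CCc2ccc(OCc3ccccc3)c(OC)c2)SCCCS1 | intermediate (not isolated)
10 | lithium (S)-4-[4-(benzyloxy)-3-methoxyphenyl]-1-(2-{2-[4-(benzyloxy)-3-methoxyphenyl]ethyl}-1,3-dithian-2-yl)butan-2-olate | COc1cc(CCC2(C[C@H](CCc3ccc(OCc4ccccc4)c(OC)c3)O[Li])SCCCS2)ccc1OCc1ccccc1 | intermediate (not isolated)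
11 | (S)-4-[4-(benzyloxy)-3-methoxyphenyl]-1-(2-{2-[4-(benzyloxy)-3-methoxyphenyl]ethyl}-1,3-dithian-2-yl)butan-2-yl acetate | COc1cc(CCC2(C[C@H](CCc3ccc(OCc4ccccc4)c(OC)c3)OC(C)=O)SCCCS2)ccc1OCc1ccccc1 | intermediate
12 | (S)-1,7-bis[4-(benzyloxy)-3-methoxyphenyl]-5-oxoheptan-3-yl acetate | COc1cc(CCC(=O)C[C@H](CCc2ccc(OCc3ccccc3)c(OC)c2)OC(C)=O)ccc1OCc1ccccc1 | intermediate
13 | (S)-1,7-bis(4-hydroxy-3-methoxyphenyl)-5-oxoheptan-3-yl acetate | COc1cc(CCC(=O)C[C@H](CCc2ccc(O)c(OC)c2)OC(C)=O)ccc1O | target

**Step count**

Total steps: 9. Longest linear sequence: 8 (steps 1, 2, 3, 5, 6, 7, 8, 9); step 4 is a one-step branch from the shared aldehyde 5.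

**Steps most likely to fail, and fallbacks**

Step 7. The benzylic O–CH2 positions may be metalated in competition with the dithiane (followed by Wittig-type rearrangement), or the hindered tertiary carbanion may open the oxirane too slowly, so that the two halves are not joined. The fallback sets out from epoxide 8 and aldehyde 5 and returns at 12; it makes the same carbon–carbon connection as an olefin by cross-metathesis and installs the carbonyl afterwards. Epoxide 8 would be homologated with excess dimethylsulfonium methylide (Me3SI, n-BuLi, THF, −10 °C → rt) to (S)-5-[4-(benzyloxy)-3-methoxyphenyl]pent-1-en-3-ol F1, with the stereocentre untouched. Acetylation (Ac2O, pyridine, DMAP, CH2Cl2, 0 °C) should give (S)-5-[4-(benzyloxy)-3-methoxyphenyl]pent-1-en-3-yl acetate F2. Aldehyde 5 would be methylenated (Ph3P=CH2, THF, 0 °C) to 1-(benzyloxy)-4-(but-3-en-1-yl)-2-methoxybenzene F3. Cross-metathesis of F2 with excess F3 (Hoveyda–Grubbs II catalyst, CH2Cl2, 40 °C) should give (S,E)-1,7-bis[4-(benzyloxy)-3-methoxyphenyl]hept-4-en-3-yl acetate F4. A Wacker oxidation of this internal allylic acetate (Pd(OAc)2 cat., benzoquinone, aq. HBF4, DMA/MeCN/H2O, rt) should place the carbonyl on the olefin carbon remote from the electron-withdrawing acetoxy group and give 12.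

Step 8. Once the ketone is unveiled next to the acetoxy-bearing carbon, acetic acid may be lost by β-elimination to the enone, or the hydrolysis may stall at the S-methylsulfonium stage. The fallback sets out from lithium alkoxide 10 and returns at 12; it unveils the ketone before the leaving group exists. Quenching 10 with aqueous NH4Cl instead of Ac2O should give (S)-4-[4-(benzyloxy)-3-methoxyphenyl]-1-(2-{2-[4-(benzyloxy)-3-methoxyphenyl]ethyl}-1,3-dithian-2-yl)butan-2-ol F5. The same alkylative hydrolysis (MeI, CaCO3, MeCN/H2O, 45 °C) should then give (S)-1,7-bis[4-(benzyloxy)-3-methoxyphenyl]-5-hydroxyheptan-3-one F6. Acetylation under acid catalysis (Ac2O, Sc(OTf)3 cat., MeCN, 0 °C), which avoids the amine bases that promote elimination, should give 12.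

Step 9. Sulfur residues carried over from step 8 may poison the palladium surface, and a prolonged reaction may allow slow loss of acetic acid from the product. The fallback sets out from 12 and returns at 13; it removes the benzyl groups by Lewis-acid ionisation instead of hydrogenolysis (BCl3, pentamethylbenzene as non-basic cation scavenger, CH2Cl2, −78 °C). This is insensitive to sulfur, and at this temperature the aryl methyl ethers, the acetate and the ketone should survive. This fallback makes no new compound (F0).

**Further compounds**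

F1 | step 7 | (S)-5-[4-(benzyloxy)-3-methoxyphenyl]pent-1-en-3-ol | C=C[C@H](CCc1ccc(OCc2ccccc2)c(OC)c1)O
F2 | step 7 | (S)-5-[4-(benzyloxy)-3-methoxyphenyl]pent-1-en-3-yl acetate | C=C[C@H](CCc1ccc(OCc2ccccc2)c(OC)c1)OC(C)=O
F3 | step 7 | 1-(benzyloxy)-4-(but-3-en-1-yl)-2-methoxybenzene | C=CCCc1ccc(OCc2ccccc2)c(OC)c1
F4 | step 7 | (S,E)-1,7-bis[4-(benzyloxy)-3-methoxyphenyl]hept-4-en-3-yl acetate | COc1cc(CC/C=C/[C@H](CCc2ccc(OCc3ccccc3)c(OC)c2)OC(C)=O)ccc1OCc1ccccc1
F5 | step 8 | (S)-4-[4-(benzyloxy)-3-methoxyphenyl]-1-(2-{2-[4-(benzyloxy)-3-methoxyphenyl]ethyl}-1,3-dithian-2-yl)butan-2-ol | COc1cc(CCC2(C[C@H](CCc3ccc(OCc4ccccc4)c(OC)c3)O)SCCCS2)ccc1OCc1ccccc1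
F6 | step 8 | (S)-1,7-bis[4-(benzyloxy)-3-methoxyphenyl]-5-hydroxyheptan-3-one | COc1cc(CCC(=O)C[C@H](CCc2ccc(OCc3ccccc3)c(OC)c2)O)ccc1OCc1ccccc1
F0 | step 9 | none | none
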